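**Plan**

- Retrosynthesis cuts the flavanone at its aryl ether O1–C2 and its acyl–arene bond C4–C4a, and the isoflavan at O1–C2 and, in the key step, at C3–C4 together with the lactone O1–C2 bond of a dihydrocoumarin.
- Enabling feature: isoflavan atoms O1–C8a–C4a–C4 (ring A with its benzylic carbon) are a masked o-quinone methide, and C2–C3 with the C3 aryl group is an arylacetyl unit. The pyran ring is therefore their formal [4+2] adduct at the lactone oxidation level.
- Forward: the pyranone ring forms first (annulation), is reduced and re-closed to the chroman, and the chromanone ring is built last on the unveiled para-oxygen of the C4 aryl group; one hydrogenolysis ends the route.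
- Stereochemistry: C4 comes from a chiral isothiourea, C3 from equilibration to trans, and flavanone C2 from asymmetric transfer hydrogenation followed by Mitsunobu inversion.
- The C4 aryl group is kept locally symmetric (two benzyloxy groups beside the link, silyl ether para), so the late acylation gives one flavanone whichever free position reacts.

Key step: step 9

Remark: (2R,3S)-HyperBTM is assumed, by analogy with its Michael addition–lactonisations, to deliver the (4S) centre; if the opposite sense is found, the catalyst antipode is used with no other change.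

**Route**

Step 1
Reactants: 1 3,5-bis(benzyloxy)phenol
Product: 3 2,6-bis(benzyloxy)-4-hydroxybenzaldehyde, via iminium chloride 2 (not isolated)
Conditions: POCl3, DMF, MeCN, 0 °C → rt; then aq. NaOAc, rt
Reagents that add atoms: N,N-dimethylformamide CN(C)C=O (formyl carbon); water O (formyl oxygen)
Why: Vilsmeier–Haack formylation of a 3,5-dialkoxyphenol goes mainly para to the free hydroxyl, between the two benzyloxy groups, and hydrolysis of iminium salt 2 releases the aldehyde, the chelated ortho-formyl isomer being the expected separable by-product.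

Step 2
Reactants: 3 2,6-bis(benzyloxy)-4-hydroxybenzaldehyde
Product: 4 2,6-bis(benzyloxy)-4-(triisopropylsilyloxy)benzaldehyde
Conditions: TIPSCl, imidazole, CH2Cl2, rt
Reagents that add atoms: triisopropylsilyl chloride CC(C)[Si](Cl)(C(C)C)C(C)C
Why: Standard silylation of the only free phenol marks the para-oxygen that must later be released alone, and the bulky silyl ether survives organolithium, carbonate, hydride and Mitsunobu conditions.

Step 3
Reactants: 5 5-(benzyloxy)-2-bromophenol; 4 2,6-bis(benzyloxy)-4-(triisopropylsilyloxy)benzaldehyde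
Product: 7 rac-5-(benzyloxy)-2-{[2,6-bis(benzyloxy)-4-(triisopropylsilyloxy)phenyl](hydroxy)methyl}phenol, via dilithio phenoxide 6 (not isolated)
Conditions: 5, n-BuLi (2.1 equiv), THF, −78 → −20 °C; then 4, −78 → 0 °C; aq. NH4Cl
Reagents that add atoms: none
Why: Deprotonation followed by bromine–lithium exchange (faster at low temperature than benzylic deprotonation of the benzyl ethers) gives the O,C-dilithio species 6, whose 1,2-addition to the non-enolisable aldehyde gives the o-hydroxybenzhydrol as a racemate, which is harmless because this carbon becomes planar in step 9.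

Step 4
Reactants: 7 rac-5-(benzyloxy)-2-{[2,6-bis(benzyloxy)-4-(triisopropylsilyloxy)phenyl](hydroxy)methyl}phenol
Product: 8 rac-5-(benzyloxy)-2-{[2,6-bis(benzyloxy)-4-(triisopropylsilyloxy)phenyl](4-methylbenzenesulfonyl)methyl}phenol
Conditions: p-TolSO2H, 4 Å molecular sieves, CH2Cl2, rt
Reagents that add atoms: p-toluenesulfinic acid Cc1ccc(cc1)S(=O)O
Why: The doubly activated benzhydrol ionises under the mild acidity of the sulfinic acid and the cation is captured at sulfur (SN1-type sulfinate alkylation), giving the storable sulfone commonly used as an o-quinone methide precursor, again as a transient racemate.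

Step 5
Reactants: 9 2,6-dimethoxyphenol
Product: 10 2-(benzyloxy)-1,3-dimethoxybenzene
Conditions: BnBr, K2CO3, DMF, rt
Reagents that add atoms: benzyl bromide BrCc1ccccc1
Why: Williamson etherification protects the future 3'-hydroxyl as a hydrogenolysable ether.

Step 6
Reactants: 10 2-(benzyloxy)-1,3-dimethoxybenzene
Product: 11 3-(benzyloxy)-1-bromo-2,4-dimethoxybenzene
Conditions: NBS (1.0 equiv), MeCN, 0 °C → rt
Reagents that add atoms: N-bromosuccinimide O=C1CCC(=O)N1Br
Why: Electrophilic aromatic bromination of a 1,2,3-trialkoxybenzene occurs para to a terminal methoxy group, since the central alkoxy group is twisted out of conjugation, and the two such positions are equivalent.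

Step 7
Reactants: 11 3-(benzyloxy)-1-bromo-2,4-dimethoxybenzene
Product: 12 ethyl 2-[3-(benzyloxy)-2,4-dimethoxyphenyl]acetate
Conditions: BrZnCH2CO2Et (1.5 equiv), Pd(dba)2 (2 mol %), Q-Phos (2 mol %), THF, rt → 50 °C
Reagents that add atoms: (2-ethoxy-2-oxoethyl)zinc bromide CCOC(=O)C[Zn]Br
Why: Palladium-catalysed cross-coupling of a Reformatsky reagent with an aryl bromide (Negishi-type ester α-arylation) works under neutral conditions on electron-rich, ortho-substituted bromides and installs the acetate unit in one operation.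

Step 8
Reactants: 12 ethyl 2-[3-(benzyloxy)-2,4-dimethoxyphenyl]acetate
Product: 13 2-[3-(benzyloxy)-2,4-dimethoxyphenyl]acetic acid
Conditions: LiOH, THF/MeOH/H2O, rt; then 1 M HCl
Reagents that add atoms: lithium hydroxide [Li+].[OH-]
Why: Saponification of an unhindered ethyl ester leaves all ether groups untouched.

Step 9
Reactants: 8 rac-5-(benzyloxy)-2-{[2,6-bis(benzyloxy)-4-(triisopropylsilyloxy)phenyl](4-methylbenzenesulfonyl)methyl}phenol; 13 2-[3-(benzyloxy)-2,4-dimethoxyphenyl]acetic acid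
Product: 17 (3R,4S)-trans-7-(benzyloxy)-3-[3-(benzyloxy)-2,4-dimethoxyphenyl]-4-[2,6-bis(benzyloxy)-4-(triisopropylsilyloxy)phenyl]chroman-2-one, via mixed pivalic anhydride 14 (not isolated), via o-quinone methide 15 (not isolated), via cis-lactone 16 (not isolated)
Conditions: (a) 13 (1.5 equiv), t-BuCOCl, i-Pr2NEt, CH2Cl2, 0 °C; (b) 8, Cs2CO3, CH2Cl2, rt, then transferred by filter cannula into (a); (c) (2R,3S)-HyperBTM (10 mol %), i-Pr2NEt, −40 °C → rt; (d) DBU (0.2 equiv), rt
Reagents that add atoms: none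
Why: The isothiourea is N-acylated by anhydride 14 and deprotonated by i-Pr2NEt to a Z-configured C1-ammonium enolate, held flat by a 1,5-O···S contact, which adds through its α-carbon to the methide carbon of pre-formed 15 and rearomatises ring A; the phenoxide then attacks the acyl ammonium carbonyl and releases the catalyst. The closest known reaction type is the isothiourea- or carbene-catalysed formal [4+2] annulation of carboxylic-acid-derived enolates with o-quinone methides to 3,4-dihydrocoumarins. The pyranone ring closes by 6-exo-trig lactonisation after the intermolecular Michael step, so C3–C4 forms first and O1–C2 second. C4 is set by the catalyst, whose phenyl group shields one enolate face while the quinone methide must align its oxygen with the acyl carbon, which fixes the methide face attacked; C3 is set at the end by DBU equilibration of the enolisable lactone α-position, which converts the expected cis adduct 16 into the trans isomer without touching the non-acidic C4–H. The step needs enantiocontrol (from the catalyst), trans diastereocontrol (from the thermodynamic preference of the two aryl groups) and C–C bond formation in preference to phenol O-acylation, which is secured by releasing 15, an (E)-configured vinylogous ester stabilised by its 3-benzyloxy group, before it meets the acyl donor.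

Step 10
Reactants: 17 (3R,4S)-trans-dihydrocoumarin (full name in the list)
Product: 18 (2R,3S)-3-[4-(benzyloxy)-2-hydroxyphenyl]-2-[3-(benzyloxy)-2,4-dimethoxyphenyl]-3-[2,6-bis(benzyloxy)-4-(triisopropylsilyloxy)phenyl]propan-1-ol
Conditions: LiBH4, THF, 0 °C → rt; then H2O
Reagents that add atoms: none
Why: Hydride reduction of the activated aryl ester lactone to phenol and primary alcohol is fast with this weakly basic reagent, so the α-centre is reduced before it can enolise, and the silyl and benzyl ethers are inert.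

Step 11
Reactants: 18 (2R,3S)-phenol–primary alcohol diol (full name in the list)
Product: 19 (3R,4S)-7-(benzyloxy)-3-[3-(benzyloxy)-2,4-dimethoxyphenyl]-4-[2,6-bis(benzyloxy)-4-(triisopropylsilyloxy)phenyl]chromane
Conditions: PPh3, DIAD, THF, 0 °C → rt
Reagents that add atoms: none
Why: Intramolecular Mitsunobu etherification (6-exo-tet displacement at the primary carbon by the phenol) is the established closure for isoflavans and involves neither stereocentre.

Step 12
Reactants: 19 (3R,4S)-silyl-protected isoflavan (full name in the list)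
Product: 20 3,5-bis(benzyloxy)-4-{(3R,4S)-7-(benzyloxy)-3-[3-(benzyloxy)-2,4-dimethoxyphenyl]chroman-4-yl}phenol
Conditions: TBAF, AcOH, THF, 0 °C
Reagents that add atoms: none
Why: Buffered fluoride desilylation frees only the para-phenol and avoids exposing the electron-rich phenoxide to air as a naked anion.

Step 13
Reactants: 21 4-hydroxybenzaldehyde
Product: 22 benzyl 4-formylphenyl carbonate
Conditions: CbzCl, Et3N, CH2Cl2, 0 °C
Reagents that add atoms: benzyl chloroformate O=C(Cl)OCc1ccccc1
Why: O-Acylation with a chloroformate gives an electron-withdrawing carbonate that keeps the later benzylic C–O bond from ionising and falls off in the final hydrogenolysis.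

Step 14
Reactants: 22 benzyl 4-formylphenyl carbonate
Product: 23 tert-butyl 3-{4-[(benzyloxycarbonyl)oxy]phenyl}-3-oxopropanoate
Conditions: N2CHCO2t-Bu, SnCl2 (10 mol %), CH2Cl2, rt
Reagents that add atoms: tert-butyl diazoacetate CC(C)(C)OC(=O)C=[N+]=[N-]
Why: Roskamp homologation (Lewis-acid-promoted addition of the diazoester, 1,2-hydride shift and loss of nitrogen) turns the aldehyde into the β-keto ester under neutral conditions that spare the carbonate.

Step 15
Reactants: 23 tert-butyl 3-{4-[(benzyloxycarbonyl)oxy]phenyl}-3-oxopropanoate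
Product: 24 tert-butyl (3R)-3-{4-[(benzyloxycarbonyl)oxy]phenyl}-3-hydroxypropanoate
Conditions: RuCl[(R,R)-TsDPEN](p-cymene) (1 mol %), HCO2H/Et3N (5:2), EtOAc, rt
Reagents that add atoms: none
Why: Noyori asymmetric transfer hydrogenation of an aryl ketone delivers hydride to one carbonyl face through the CH/π-organised six-membered transition state, the (R,R) catalyst giving the (R) carbinol, and the weakly acidic medium leaves carbonate and tert-butyl ester intact.

Step 16
Reactants: 20 3,5-bis(benzyloxy)-4-{(3R,4S)-isoflavan-4-yl}phenol (full name in the list); 24 tert-butyl (3R)-3-{4-[(benzyloxycarbonyl)oxy]phenyl}-3-hydroxypropanoate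
Product: 25 tert-butyl (3S)-3-{4-[(benzyloxycarbonyl)oxy]phenyl}-3-(3,5-bis(benzyloxy)-4-{(3R,4S)-7-(benzyloxy)-3-[3-(benzyloxy)-2,4-dimethoxyphenyl]chroman-4-yl}phenoxy)propanoate
Conditions: PPh3, DIAD, toluene, 0 °C → rt
Reagents that add atoms: none
Why: Mitsunobu etherification displaces the alkoxyphosphonium group by the unhindered phenol in an SN2 step with inversion, turning the (R) alcohol into the (S) ether that becomes flavanone C2, while the carbonate-bearing ring disfavours ionisation and the tert-butyl ester tempers β-elimination.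

Step 17
Reactants: 25 (3S)-tert-butyl ester (full name in the list)
Product: 27 (3S)-3-{4-[(benzyloxycarbonyl)oxy]phenyl}-3-(3,5-bis(benzyloxy)-4-{(3R,4S)-7-(benzyloxy)-3-[3-(benzyloxy)-2,4-dimethoxyphenyl]chroman-4-yl}phenoxy)propanoic acid, via trimethylsilyl ester 26 (not isolated)
Conditions: TMSOTf, 2,6-lutidine, CH2Cl2, 0 °C; then pH 5 phosphate buffer
Reagents that add atoms: none
Why: Silyl-triflate-mediated tert-butyl ester cleavage gives silyl ester 26 and 2-methylpropene under lutidine buffering, so no tert-butyl cation can alkylate the electron-rich rings and no base is present to trigger β-elimination of the aryloxy group or loss of the carbonate, and the buffer then hydrolyses 26.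

Step 18
Reactants: 27 (3S)-3-aryl-3-aryloxypropanoic acid (full name in the list)
Product: 29 benzyl 4-[(2S)-5,7-bis(benzyloxy)-6-{(3R,4S)-7-(benzyloxy)-3-[3-(benzyloxy)-2,4-dimethoxyphenyl]chroman-4-yl}-4-oxochroman-2-yl]phenyl carbonate, via mixed trifluoroacetic anhydride 28 (not isolated)
Conditions: (CF3CO)2O, CH2Cl2, 0 °C → rt
Reagents that add atoms: none
Why: The mixed anhydride 28 acylates the trioxygenated ring intramolecularly ortho to the ether oxygen (Friedel–Crafts acylation of a 3-aryloxypropanoic acid to a chroman-4-one), the two candidate positions being equivalent, and the carbonate-deactivated benzylic ether should keep its (S) configuration in this mildly acidic medium.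

Step 19
Reactants: 29 fully protected flavanone–isoflavan (full name in the list)
Product: 31 (2S)-5,7-dihydroxy-6-[(3R,4S)-7-hydroxy-3-(3-hydroxy-2,4-dimethoxyphenyl)chroman-4-yl]-2-(4-hydroxyphenyl)chroman-4-one, via aryl hydrogen carbonate 30 (not isolated)
Conditions: H2 (1 atm), 10% Pd/C, EtOAc/THF, rt
Reagents that add atoms: none
Why: Catalytic hydrogenolysis removes the four benzyl ethers and the benzyl carbonate (whose carbonic acid 30 loses CO2) under neutral conditions, avoiding the base-induced chalcone opening that would racemise a 4'-hydroxyflavanone.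

**Compound list**

1 | 3,5-bis(benzyloxy)phenol | Oc1cc(OCc2ccccc2)cc(OCc2ccccc2)c1 | starting material
2 | [2,6-bis(benzyloxy)-4-hydroxyphenyl]methylidene-dimethyliminium chloride | C[N+](C)=Cc1c(OCc2ccccc2)cc(O)cc1OCc1ccccc1.[Cl-] | intermediate
3 | 2,6-bis(benzyloxy)-4-hydroxybenzaldehyde | O=Cc1c(OCc2ccccc2)cc(O)cc1OCc1ccccc1 | intermediate
4 | 2,6-bis(benzyloxy)-4-(triisopropylsilyloxy)benzaldehyde | O=Cc1c(OCc2ccccc2)cc(O[Si](C(C)C)(C(C)C)C(C)C)cc1OCc1ccccc1 | intermediate
5 | 5-(benzyloxy)-2-bromophenol | Oc1cc(OCc2ccccc2)ccc1Br | starting material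
6 | lithium 5-(benzyloxy)-2-lithiophenoxide | [Li]Oc1cc(OCc2ccccc2)ccc1[Li] | intermediate
7 | rac-5-(benzyloxy)-2-{[2,6-bis(benzyloxy)-4-(triisopropylsilyloxy)phenyl](hydroxy)methyl}phenol | OC(c1ccc(OCc2ccccc2)cc1O)c1c(OCc2ccccc2)cc(O[Si](C(C)C)(C(C)C)C(C)C)cc1OCc1ccccc1 | intermediate
8 | rac-5-(benzyloxy)-2-{[2,6-bis(benzyloxy)-4-(triisopropylsilyloxy)phenyl](4-methylbenzenesulfonyl)methyl}phenol | Cc1ccc(cc1)S(=O)(=O)C(c1ccc(OCc2ccccc2)cc1O)c1c(OCc2ccccc2)cc(O[Si](C(C)C)(C(C)C)C(C)C)cc1OCc1ccccc1 | intermediate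
9 | 2,6-dimethoxyphenol | COc1cccc(OC)c1O | starting material
10 | 2-(benzyloxy)-1,3-dimethoxybenzene | COc1cccc(OC)c1OCc1ccccc1 | intermediate
11 | 3-(benzyloxy)-1-bromo-2,4-dimethoxybenzene | COc1ccc(Br)c(OC)c1OCc1ccccc1 | intermediate
12 | ethyl 2-[3-(benzyloxy)-2,4-dimethoxyphenyl]acetate | CCOC(=O)Cc1ccc(OC)c(OCc2ccccc2)c1OC | intermediate
13 | 2-[3-(benzyloxy)-2,4-dimethoxyphenyl]acetic acid | COc1ccc(CC(=O)O)c(OC)c1OCc1ccccc1 | intermediate
14 | 2-[3-(benzyloxy)-2,4-dimethoxyphenyl]acetic pivalic anhydride | COc1ccc(CC(=O)OC(=O)C(C)(C)C)c(OC)c1OCc1ccccc1 | intermediate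
15 | (E)-3-(benzyloxy)-6-{[2,6-bis(benzyloxy)-4-(triisopropylsilyloxy)phenyl]methylidene}cyclohexa-2,4-dien-1-one | O=C1C=C(OCc2ccccc2)C=C/C1=C\c1c(OCc2ccccc2)cc(O[Si](C(C)C)(C(C)C)C(C)C)cc1OCc1ccccc1 | intermediate
16 | (3S,4S)-cis-7-(benzyloxy)-3-[3-(benzyloxy)-2,4-dimethoxyphenyl]-4-[2,6-bis(benzyloxy)-4-(triisopropylsilyloxy)phenyl]chroman-2-one | COc1ccc([C@H]2C(=O)Oc3cc(OCc4ccccc4)ccc3[C@H]2c2c(OCc3ccccc3)cc(O[Si](C(C)C)(C(C)C)C(C)C)cc2OCc2ccccc2)c(OC)c1OCc1ccccc1 | intermediate
17 | (3R,4S)-trans-7-(benzyloxy)-3-[3-(benzyloxy)-2,4-dimethoxyphenyl]-4-[2,6-bis(benzyloxy)-4-(triisopropylsilyloxy)phenyl]chroman-2-one | COc1ccc([C@@H]2C(=O)Oc3cc(OCc4ccccc4)ccc3[C@H]2c2c(OCc3ccccc3)cc(O[Si](C(C)C)(C(C)C)C(C)C)cc2OCc2ccccc2)c(OC)c1OCc1ccccc1 | intermediate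
18 | (2R,3S)-3-[4-(benzyloxy)-2-hydroxyphenyl]-2-[3-(benzyloxy)-2,4-dimethoxyphenyl]-3-[2,6-bis(benzyloxy)-4-(triisopropylsilyloxy)phenyl]propan-1-ol | COc1ccc([C@H](CO)[C@@H](c2ccc(OCc3ccccc3)cc2O)c2c(OCc3ccccc3)cc(O[Si](C(C)C)(C(C)C)C(C)C)cc2OCc2ccccc2)c(OC)c1OCc1ccccc1 | intermediate
19 | (3R,4S)-7-(benzyloxy)-3-[3-(benzyloxy)-2,4-dimethoxyphenyl]-4-[2,6-bis(benzyloxy)-4-(triisopropylsilyloxy)phenyl]chromane | COc1ccc([C@@H]2COc3cc(OCc4ccccc4)ccc3[C@H]2c2c(OCc3ccccc3)cc(O[Si](C(C)C)(C(C)C)C(C)C)cc2OCc2ccccc2)c(OC)c1OCc1ccccc1 | intermediate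
20 | 3,5-bis(benzyloxy)-4-{(3R,4S)-7-(benzyloxy)-3-[3-(benzyloxy)-2,4-dimethoxyphenyl]chroman-4-yl}phenol | COc1ccc([C@@H]2COc3cc(OCc4ccccc4)ccc3[C@H]2c2c(OCc3ccccc3)cc(O)cc2OCc2ccccc2)c(OC)c1OCc1ccccc1 | intermediate
21 | 4-hydroxybenzaldehyde | O=Cc1ccc(O)cc1 | starting material
22 | benzyl 4-formylphenyl carbonate | O=Cc1ccc(OC(=O)OCc2ccccc2)cc1 | intermediate
23 | tert-butyl 3-{4-[(benzyloxycarbonyl)oxy]phenyl}-3-oxopropanoate | CC(C)(C)OC(=O)CC(=O)c1ccc(OC(=O)OCc2ccccc2)cc1 | intermediate
24 | tert-butyl (3R)-3-{4-[(benzyloxycarbonyl)oxy]phenyl}-3-hydroxypropanoate | CC(C)(C)OC(=O)C[C@@H](O)c1ccc(OC(=O)OCc2ccccc2)cc1 | intermediate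
25 | tert-butyl (3S)-3-{4-[(benzyloxycarbonyl)oxy]phenyl}-3-(3,5-bis(benzyloxy)-4-{(3R,4S)-7-(benzyloxy)-3-[3-(benzyloxy)-2,4-dimethoxyphenyl]chroman-4-yl}phenoxy)propanoate | COc1ccc([C@@H]2COc3cc(OCc4ccccc4)ccc3[C@H]2c2c(OCc3ccccc3)cc(O[C@@H](CC(=O)OC(C)(C)C)c3ccc(OC(=O)OCc4ccccc4)cc3)cc2OCc2ccccc2)c(OC)c1OCc1ccccc1 | intermediate
26 | trimethylsilyl (3S)-3-{4-[(benzyloxycarbonyl)oxy]phenyl}-3-(3,5-bis(benzyloxy)-4-{(3R,4S)-7-(benzyloxy)-3-[3-(benzyloxy)-2,4-dimethoxyphenyl]chroman-4-yl}phenoxy)propanoate | COc1ccc([C@@H]2COc3cc(OCc4ccccc4)ccc3[C@H]2c2c(OCc3ccccc3)cc(O[C@@H](CC(=O)O[Si](C)(C)C)c3ccc(OC(=O)OCc4ccccc4)cc3)cc2OCc2ccccc2)c(OC)c1OCc1ccccc1 | intermediate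
27 | (3S)-3-{4-[(benzyloxycarbonyl)oxy]phenyl}-3-(3,5-bis(benzyloxy)-4-{(3R,4S)-7-(benzyloxy)-3-[3-(benzyloxy)-2,4-dimethoxyphenyl]chroman-4-yl}phenoxy)propanoic acid | COc1ccc([C@@H]2COc3cc(OCc4ccccc4)ccc3[C@H]2c2c(OCc3ccccc3)cc(O[C@@H](CC(=O)O)c3ccc(OC(=O)OCc4ccccc4)cc3)cc2OCc2ccccc2)c(OC)c1OCc1ccccc1 | intermediate
28 | mixed anhydride of acid 27 with trifluoroacetic acid | COc1ccc([C@@H]2COc3cc(OCc4ccccc4)ccc3[C@H]2c2c(OCc3ccccc3)cc(O[C@@H](CC(=O)OC(=O)C(F)(F)F)c3ccc(OC(=O)OCc4ccccc4)cc3)cc2OCc2ccccc2)c(OC)c1OCc1ccccc1 | intermediate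
29 | benzyl 4-[(2S)-5,7-bis(benzyloxy)-6-{(3R,4S)-7-(benzyloxy)-3-[3-(benzyloxy)-2,4-dimethoxyphenyl]chroman-4-yl}-4-oxochroman-2-yl]phenyl carbonate | COc1ccc([C@@H]2COc3cc(OCc4ccccc4)ccc3[C@H]2c2c(OCc3ccccc3)cc3c(c2OCc2ccccc2)C(=O)C[C@@H](c2ccc(OC(=O)OCc4ccccc4)cc2)O3)c(OC)c1OCc1ccccc1 | intermediate
30 | 4-[(2S)-5,7-dihydroxy-6-{(3R,4S)-7-hydroxy-3-(3-hydroxy-2,4-dimethoxyphenyl)chroman-4-yl}-4-oxochroman-2-yl]phenyl hydrogen carbonate | COc1ccc([C@@H]2COc3cc(O)ccc3[C@H]2c2c(O)cc3c(c2O)C(=O)C[C@@H](c2ccc(OC(=O)O)cc2)O3)c(OC)c1O | intermediate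
31 | (2S)-5,7-dihydroxy-6-[(3R,4S)-7-hydroxy-3-(3-hydroxy-2,4-dimethoxyphenyl)chroman-4-yl]-2-(4-hydroxyphenyl)chroman-4-one (CNP0267463.1) | COc1ccc([C@@H]2COc3cc(O)ccc3[C@H]2c2c(O)cc3c(c2O)C(=O)C[C@@H](c2ccc(O)cc2)O3)c(OC)c1O | target

**Step count and risks**

Total steps: 19. Longest linear sequence: 12 steps (steps 1–4, 9–12 and 16–19 from phenol 1; the branch from 9 through steps 5–8 is equally long).

Steps most likely to fail:

Step 9. The catalyst-bound enolate may add too slowly to a methide carbon that is deactivated by the trioxygenated aryl group and shielded by its two ortho benzyloxy groups, so that the quinone methide oligomerises or re-adds sulfinate, or the face selectivity may be low. The fallback leaves ammonium-enolate catalysis for carbene catalysis on a pre-formed activated ester. It sets out from acid 13 and sulfone 8. Acid 13 is esterified (EDC·HCl, 4-nitrophenol, catalytic DMAP) to 4-nitrophenyl 2-[3-(benzyloxy)-2,4-dimethoxyphenyl]acetate F1. F1 and 8 are then combined with Cs2CO3 and an aminoindanol-derived N-mesityl triazolium tetrafluoroborate (the antipode that gives the 4S series) in THF. The carbonate releases 15 and the free carbene in one pot, the carbene converts F1 into an azolium enolate that can be run warmer than the isothiourea system, and the same Michael addition–lactonisation followed by DBU equilibration returns the route at lactone 17.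

Step 16. The activated β-hydroxy ester may undergo β-elimination to the cinnamate, or transfer of the carbonate to the phenoxide may occur, faster than the SN2 displacement. The fallback removes the acidic α-hydrogens from the alcohol partner and adds the acid oxidation level afterwards. It sets out from aldehyde 22 and phenol 20. Asymmetric allylboration of 22 with (+)-Ipc2B(allyl) (the antipode giving the R carbinol; ethanolamine work-up to spare the carbonate) gives benzyl 4-[(1R)-1-hydroxybut-3-en-1-yl]phenyl carbonate F2. Mitsunobu coupling of F2 with 20 gives, with inversion, the (S)-homoallyl aryl ether F3. Lemieux–Johnson cleavage (catalytic OsO4, NaIO4, 2,6-lutidine) gives the (S)-3-aryloxy-3-arylpropanal F4, and Pinnick oxidation (NaClO2, NaH2PO4, 2-methylbut-2-ene) returns the route at acid 27.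

Step 18. Acid-promoted ionisation of the benzylic aryl ether (erosion of the flavanone centre or fragmentation to a cinnamic acid) or protolytic cleavage of the diarylmethine link may compete with ring closure. The fallback builds the ketone ring first and adds the aryl group last by asymmetric conjugate addition, so no acid-labile stereocentre is present during the acylation. It sets out from phenol 20. C-Acetylation ortho to the free hydroxyl (Ac2O, BF3·OEt2, 0 °C) gives the 2-hydroxyacetophenone F5. Condensation with DMF dimethyl acetal gives the enaminone F6, and acid-induced cyclisation gives the 5,7-bis(benzyloxy)chromone F7. Addition of 4-(benzyloxy)phenylboronic acid catalysed by Pd(OCOCF3)2 and the t-BuPyOx antipode that gives the 2S centre (NH4PF6, water, 1,2-dichloroethane, 60 °C) gives the benzyl-protected (2S)-flavanone F8. Hydrogenolysis as in step 19 returns the route at target 31.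

**Further compounds**

F1 | step 9 | 4-nitrophenyl 2-[3-(benzyloxy)-2,4-dimethoxyphenyl]acetate | COc1ccc(CC(=O)Oc2ccc(cc2)[N+](=O)[O-])c(OC)c1OCc1ccccc1
F2 | step 16 | benzyl 4-[(1R)-1-hydroxybut-3-en-1-yl]phenyl carbonate | C=CC[C@@H](O)c1ccc(OC(=O)OCc2ccccc2)cc1
F3 | step 16 | benzyl 4-[(1S)-1-(3,5-bis(benzyloxy)-4-{(3R,4S)-7-(benzyloxy)-3-[3-(benzyloxy)-2,4-dimethoxyphenyl]chroman-4-yl}phenoxy)but-3-en-1-yl]phenyl carbonate | COc1ccc([C@@H]2COc3cc(OCc4ccccc4)ccc3[C@H]2c2c(OCc3ccccc3)cc(O[C@@H](CC=C)c3ccc(OC(=O)OCc4ccccc4)cc3)cc2OCc2ccccc2)c(OC)c1OCc1ccccc1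
F4 | step 16 | benzyl 4-[(1S)-1-(3,5-bis(benzyloxy)-4-{(3R,4S)-7-(benzyloxy)-3-[3-(benzyloxy)-2,4-dimethoxyphenyl]chroman-4-yl}phenoxy)-3-oxopropyl]phenyl carbonate | COc1ccc([C@@H]2COc3cc(OCc4ccccc4)ccc3[C@H]2c2c(OCc3ccccc3)cc(O[C@@H](CC=O)c3ccc(OC(=O)OCc4ccccc4)cc3)cc2OCc2ccccc2)c(OC)c1OCc1ccccc1
F5 | step 18 | 1-{2,4-bis(benzyloxy)-6-hydroxy-3-[(3R,4S)-7-(benzyloxy)-3-[3-(benzyloxy)-2,4-dimethoxyphenyl]chroman-4-yl]phenyl}ethan-1-one | COc1ccc([C@@H]2COc3cc(OCc4ccccc4)ccc3[C@H]2c2c(OCc3ccccc3)c(C(C)=O)c(O)cc2OCc2ccccc2)c(OC)c1OCc1ccccc1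
F6 | step 18 | (E)-1-{2,4-bis(benzyloxy)-6-hydroxy-3-[(3R,4S)-7-(benzyloxy)-3-[3-(benzyloxy)-2,4-dimethoxyphenyl]chroman-4-yl]phenyl}-3-(dimethylamino)prop-2-en-1-one | COc1ccc([C@@H]2COc3cc(OCc4ccccc4)ccc3[C@H]2c2c(OCc3ccccc3)c(C(=O)/C=C/N(C)C)c(O)cc2OCc2ccccc2)c(OC)c1OCc1ccccc1
F7 | step 18 | 5,7-bis(benzyloxy)-6-{(3R,4S)-7-(benzyloxy)-3-[3-(benzyloxy)-2,4-dimethoxyphenyl]chroman-4-yl}-4H-chromen-4-one | COc1ccc([C@@H]2COc3cc(OCc4ccccc4)ccc3[C@H]2c2c(OCc3ccccc3)cc3occc(=O)c3c2OCc2ccccc2)c(OC)c1OCc1ccccc1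
F8 | step 18 | (2S)-5,7-bis(benzyloxy)-2-[4-(benzyloxy)phenyl]-6-{(3R,4S)-7-(benzyloxy)-3-[3-(benzyloxy)-2,4-dimethoxyphenyl]chroman-4-yl}chroman-4-one | COc1ccc([C@@H]2COc3cc(OCc4ccccc4)ccc3[C@H]2c2c(OCc3ccccc3)cc3c(c2OCc2ccccc2)C(=O)C[C@@H](c2ccc(OCc4ccccc4)cc2)O3)c(OC)c1OCc1ccccc1
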